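**Retrosynthetic overview**
1. The (Z)-enol ether C(sp2)–O bond is cut last (Ullmann-type C–O coupling, retention at both partners). This gives the (S)-carbinol of the chromene half and a (Z)-iodoalkene, the latter made from propargyl alcohol and an aryl Grignard reagent by anti-carbomagnesiation/iodinolysis.
2. The (S)-carbinol comes from the 6-acetylchromene by CBS reduction, and the chromene from its 3,4-dihydro form by dehydrogenation of C3–C4.
3. The pyran ring is the only ring made in the route (both benzene rings are bought). It is built in one operation from a phenol, formaldehyde and isobutene: an o-quinone methide hetero-Diels–Alder reaction closes it by forming C4–C3 together with O1–C2.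
4. Enabling feature: O1 on C8a is ortho to C4a, which carries C4, so O1–C8a–C4a–C4 is a latent o-quinone methide. C2 is a quaternary gem-dimethyl carbon, so C2–C3 is isobutene. The 7-methoxy group para to C4a later allows hydride abstraction at C4 to raise C3–C4 to the alkene.

Key step: step 1

Assumption: phenol 1 is taken as a catalogue compound; the locants O1, C2 to C8a refer to the 2H-chromene ring of the target.

**Step 1**
Reactants: 1 1-(4-hydroxy-2-methoxyphenyl)ethan-1-one; 2 2-methylpropene (isobutene)
Product: 5 1-(7-methoxy-2,2-dimethyl-3,4-dihydro-2H-chromen-6-yl)ethan-1-one, via benzodioxaborin 3 (not isolated), via o-quinone methide 4 (not isolated)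
Conditions: PhB(OH)2 (1.1 equiv), (CH2O)n (2 equiv), EtCO2H (cat.), toluene, reflux, Dean–Stark; then 2 (large excess), sealed vessel, 180 °C
Reagents that add atoms: formaldehyde (used as paraformaldehyde), C=O
Why: Phenylboronic acid esterifies the phenol oxygen of 1 and delivers formaldehyde through a six-membered boronate transition state to the free ortho carbon para to the methoxy group, giving the cyclic boronate 3; at 180 °C 3 loses its PhB=O unit in a retro-hetero-Diels–Alder sense, and the o-quinone methide 4 (O1=C8a–C4a=C4) is captured by isobutene in an inverse-electron-demand hetero-Diels–Alder reaction. The closest known reaction type is the boronic acid-templated ortho-hydroxyalkylation of phenols followed by thermolysis of the 2-phenyl-4H-1,3,2-benzodioxaborin in the presence of a 1,1-disubstituted alkene, an established entry to 2,2-disubstituted chromans. The dihydropyran ring is closed by a concerted but asynchronous [4+2] cycloaddition in which the C4–C3 bond forms ahead of the O1–C2 bond; no stereocentre is created. Three selectivities are needed: ortho-regioselectivity (secured by the boron tether on the phenol oxygen and by the lower hindrance of the position para to OMe compared with the position between the two oxygens), mono-functionalisation (the boronate ties up the phenol after one hydroxymethylation) and the orientation of the cycloaddition (the electrophilic methide carbon C4 bonds to the CH2 terminus of isobutene, and O1 to the gem-dimethyl carbon C2, which best carries positive charge). The acetyl group para to O1 makes 4 a more reactive heterodiene toward the unactivated alkene, and slow thermal release of 4 into a large excess of isobutene should suppress its self-condensation. The ring is delivered at the chroman oxidation level, and the C3=C4 double bond follows in step 2.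

**Step 2**
Reactants: 5 1-(7-methoxy-2,2-dimethyl-3,4-dihydro-2H-chromen-6-yl)ethan-1-one
Product: 6 1-(7-methoxy-2,2-dimethyl-2H-chromen-6-yl)ethan-1-one (encecalin)
Conditions: DDQ (1.3 equiv), 1,4-dioxane, reflux
Reagents that add atoms: none
Why: DDQ dehydrogenation of a 2,2-dimethylchroman: hydride abstraction from C4 gives a benzylic cation stabilised by O1 (ortho) and the 7-methoxy group (para to C4a), loss of H3 installs C3=C4, and the quaternary C2 rules out further oxidation.

**Step 3**
Reactants: 6 1-(7-methoxy-2,2-dimethyl-2H-chromen-6-yl)ethan-1-one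
Product: 7 (1S)-1-(7-methoxy-2,2-dimethyl-2H-chromen-6-yl)ethan-1-ol
Conditions: (R)-2-methyl-CBS-oxazaborolidine (10 mol %), BH3·SMe2 (0.7 equiv, slow addition), THF, −20 °C; MeOH quench, aq. NaHCO3 work-up, Et3N-deactivated silica
Reagents that add atoms: none
Why: Corey–Bakshi–Shibata reduction: the (R)-oxazaborolidine–borane complex binds the ketone with aryl as the large and methyl as the small group and delivers hydride to the Re face, which sets the (S)-carbinol centre, while the catalysed ketone reduction should outrun hydroboration of the C3=C4 bond at −20 °C.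

**Step 4**
Reactants: 8 2-bromo-5-methylphenol
Product: 9 [(2-bromo-5-methylphenoxy)methoxy]tri(propan-2-yl)silane
Conditions: NaH, THF, 0 °C; then (i-Pr)3SiOCH2Cl, 0 °C to rt
Reagents that add atoms: (triisopropylsiloxy)methyl chloride (TOM-Cl), CC(C)[Si](OCCl)(C(C)C)C(C)C
Why: Williamson-type O-alkylation of the sodium phenoxide by the α-chloro ether (as for MOM or SEM ethers) gives a silyl formal that is inert to Grignard and copper reagents and to carbonate base, and that fluoride removes at room temperature at the end.

**Step 5**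
Reactants: 9 [(2-bromo-5-methylphenoxy)methoxy]tri(propan-2-yl)silane; 10 prop-2-yn-1-ol
Product: 13 (2Z)-3-iodo-2-[4-methyl-2-({[tri(propan-2-yl)silyl]oxy}methoxy)phenyl]prop-2-en-1-ol, via aryl Grignard reagent 11 (not isolated), via alkenylmagnesium chelate 12 (not isolated)
Conditions: 9, Mg, THF, rt (gives 11); 10, i-PrMgBr (1.0 equiv), THF, 0 °C, then 11 (1.5 equiv), CuI (10 mol %), rt; then iodine, −78 to 0 °C
Reagents that add atoms: iodine, [I][I]
Why: Copper-catalysed anti-carbomagnesiation of the magnesium alkoxide of propargyl alcohol: the aryl group adds to C2 and magnesium ends on C3 cis to the CH2O group in the five-membered chelate 12, so iodinolysis with retention gives the (Z)-iodoalkene with iodine cis to CH2OH and trans to the aryl group, as the enol ether geometry of the target requires.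

**Step 6**
Reactants: 13 (2Z)-3-iodo-2-[4-methyl-2-({[tri(propan-2-yl)silyl]oxy}methoxy)phenyl]prop-2-en-1-ol
Product: 14 tert-butyl({(2Z)-3-iodo-2-[4-methyl-2-({[tri(propan-2-yl)silyl]oxy}methoxy)phenyl]prop-2-en-1-yl}oxy)dimethylsilane
Conditions: TBSCl, imidazole, CH2Cl2, 0 °C to rt
Reagents that add atoms: tert-butyldimethylsilyl chloride (TBSCl), CC(C)(C)[Si](C)(C)Cl
Why: Standard silyl ether formation on the primary allylic alcohol, which would otherwise compete with 7 as the nucleophile in the C–O coupling.

**Step 7**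
Reactants: 7 (1S)-1-(7-methoxy-2,2-dimethyl-2H-chromen-6-yl)ethan-1-ol; 14 tert-butyl({(2Z)-3-iodo-2-[4-methyl-2-({[tri(propan-2-yl)silyl]oxy}methoxy)phenyl]prop-2-en-1-yl}oxy)dimethylsilane
Product: 15 tert-butyl{[(2Z)-3-[(1S)-1-(7-methoxy-2,2-dimethyl-2H-chromen-6-yl)ethoxy]-2-[4-methyl-2-({[tri(propan-2-yl)silyl]oxy}methoxy)phenyl]prop-2-en-1-yl]oxy}dimethylsilane
Conditions: CuI (10 mol %), 3,4,7,8-tetramethyl-1,10-phenanthroline (20 mol %), Cs2CO3 (1.5 equiv), 14 (1.3 equiv), toluene, 80 °C
Reagents that add atoms: none
Why: Ullmann-type C–O cross-coupling of an alkenyl iodide with an alcohol under monovalent copper/phenanthroline catalysis proceeds with retention of the double-bond geometry and never breaks the C–O bond of the carbinol, so the (Z)-enol ether and the (S)-centre are both carried over unchanged, and the basic, non-polar medium avoids ionisation of the doubly donor-activated benzylic position.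

**Step 8**
Reactants: 15 tert-butyl{[(2Z)-3-[(1S)-1-(7-methoxy-2,2-dimethyl-2H-chromen-6-yl)ethoxy]-2-[4-methyl-2-({[tri(propan-2-yl)silyl]oxy}methoxy)phenyl]prop-2-en-1-yl]oxy}dimethylsilane
Product: 16 2-[(1Z)-3-hydroxy-1-{[(1S)-1-(7-methoxy-2,2-dimethyl-2H-chromen-6-yl)ethyl]oxy}prop-1-en-2-yl]-5-methylphenol (CNP0279099.1)
Conditions: TBAF (4 equiv), THF, 0 °C to rt; aq. NaHCO3 work-up
Reagents that add atoms: none
Why: Fluoride-mediated desilylation cleaves the primary TBS ether and the Si–O bond of the silyl formal, whose hemiformal then loses formaldehyde to free the phenol, and these basic room-temperature conditions spare the acid-labile enol ether and the ionisable benzylic ether, so the (S)-centre and the (Z)-geometry are not touched.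

**Compound list**
1 | 1-(4-hydroxy-2-methoxyphenyl)ethan-1-one | COc1cc(O)ccc1C(C)=O | starting material
2 | 2-methylpropene (isobutene) | CC(C)=C | starting material
3 | 1-(7-methoxy-2-phenyl-4H-1,3,2-benzodioxaborin-6-yl)ethan-1-one | COc1cc2c(cc1C(C)=O)COB(c1ccccc1)O2 | intermediate
4 | 4-acetyl-3-methoxy-6-methylidenecyclohexa-2,4-dien-1-one | COC1=CC(=O)C(=C)C=C1C(C)=O | intermediate
5 | 1-(7-methoxy-2,2-dimethyl-3,4-dihydro-2H-chromen-6-yl)ethan-1-one | COc1cc2c(cc1C(C)=O)CCC(C)(C)O2 | intermediate
6 | 1-(7-methoxy-2,2-dimethyl-2H-chromen-6-yl)ethan-1-one (encecalin) | COc1cc2c(cc1C(C)=O)C=CC(C)(C)O2 | intermediate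
7 | (1S)-1-(7-methoxy-2,2-dimethyl-2H-chromen-6-yl)ethan-1-ol | COc1cc2c(cc1[C@H](C)O)C=CC(C)(C)O2 | intermediate
8 | 2-bromo-5-methylphenol | Cc1ccc(Br)c(O)c1 | starting material
9 | [(2-bromo-5-methylphenoxy)methoxy]tri(propan-2-yl)silane | Cc1ccc(Br)c(OCO[Si](C(C)C)(C(C)C)C(C)C)c1 | intermediate
10 | prop-2-yn-1-ol | C#CCO | starting material
11 | bromo[4-methyl-2-({[tri(propan-2-yl)silyl]oxy}methoxy)phenyl]magnesium | Cc1ccc([Mg]Br)c(OCO[Si](C(C)C)(C(C)C)C(C)C)c1 | intermediate
12 | 4-[4-methyl-2-({[tri(propan-2-yl)silyl]oxy}methoxy)phenyl]-2,5-dihydro-1,2-oxamagnesole | Cc1ccc(C2=C[Mg]OC2)c(OCO[Si](C(C)C)(C(C)C)C(C)C)c1 | intermediate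
13 | (2Z)-3-iodo-2-[4-methyl-2-({[tri(propan-2-yl)silyl]oxy}methoxy)phenyl]prop-2-en-1-ol | OC/C(=C\I)c1ccc(C)cc1OCO[Si](C(C)C)(C(C)C)C(C)C | intermediate
14 | tert-butyl({(2Z)-3-iodo-2-[4-methyl-2-({[tri(propan-2-yl)silyl]oxy}methoxy)phenyl]prop-2-en-1-yl}oxy)dimethylsilane | CC(C)(C)[Si](C)(C)OC/C(=C\I)c1ccc(C)cc1OCO[Si](C(C)C)(C(C)C)C(C)C | intermediate
15 | tert-butyl{[(2Z)-3-[(1S)-1-(7-methoxy-2,2-dimethyl-2H-chromen-6-yl)ethoxy]-2-[4-methyl-2-({[tri(propan-2-yl)silyl]oxy}methoxy)phenyl]prop-2-en-1-yl]oxy}dimethylsilane | COc1cc2c(cc1[C@H](C)O/C=C(\CO[Si](C)(C)C(C)(C)C)c1ccc(C)cc1OCO[Si](C(C)C)(C(C)C)C(C)C)C=CC(C)(C)O2 | intermediate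
16 | 2-[(1Z)-3-hydroxy-1-{[(1S)-1-(7-methoxy-2,2-dimethyl-2H-chromen-6-yl)ethyl]oxy}prop-1-en-2-yl]-5-methylphenol | COc1cc2c(cc1[C@H](C)O/C=C(\CO)c1ccc(C)cc1O)C=CC(C)(C)O2 | target

**Step count**
Total: 8 steps. Longest linear sequence: 5 steps (steps 1, 2, 3, 7, 8 or steps 4, 5, 6, 7, 8).

**Steps most likely to fail**

Step 1. The hydroxymethylation may go to the ortho position between the two oxygens, or the o-quinone methide may oligomerise faster than it adds isobutene. The fallback sets out from 1 and comes back at 6 (it also replaces step 2); it closes the same ring at C3=C4 by olefin metathesis. Phenol 1 is iodinated ortho to the hydroxyl group (NIS, TsOH cat., MeCN, rt) to 1-(4-hydroxy-5-iodo-2-methoxyphenyl)ethan-1-one F1. Suzuki–Miyaura vinylation (potassium vinyltrifluoroborate, PdCl2(dppf), K2CO3, THF/H2O, 70 °C) should give 1-(5-ethenyl-4-hydroxy-2-methoxyphenyl)ethan-1-one F2. O-Alkylation with tert-butyl 2-methylbut-3-en-2-yl carbonate under zerovalent palladium catalysis (Pd(PPh3)4, THF, 0 °C) should give the tertiary allyl ether 1-{5-ethenyl-2-methoxy-4-[(2-methylbut-3-en-2-yl)oxy]phenyl}ethan-1-one F3. Ring-closing metathesis (second-generation Grubbs catalyst RuCl2(=CHPh)(H2IMes)(PCy3), CH2Cl2, 40 °C) should then give 6 directly.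

Step 7. Two hindered partners may couple slowly, and at 80 °C the product ether may suffer base-induced elimination or ionisation. The fallback sets out from 14 and comes back at 15. Iodine–lithium exchange on 14 (t-BuLi, Et2O, −78 °C) and trapping with 2-isopropoxy-4,4,5,5-tetramethyl-1,3,2-dioxaborolane should give, with retention, tert-butyldimethyl({(2Z)-2-[4-methyl-2-({[tri(propan-2-yl)silyl]oxy}methoxy)phenyl]-3-(4,4,5,5-tetramethyl-1,3,2-dioxaborolan-2-yl)prop-2-en-1-yl}oxy)silane F4. Oxidative Chan–Lam-type etherification of this alkenyl boronate with 7, mediated by divalent copper (Cu(OAc)2, Et3N, 4 Å molecular sieves, CH2Cl2, air, rt), should give 15 at room temperature with the geometry retained.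

Step 3. Facial selectivity may be incomplete, borane may hydroborate the C3=C4 bond, or the carbinol may lose enantiopurity by ionisation during work-up. The fallback sets out from 6 and comes back at 7. NaBH4 (MeOH, 0 °C) reduces 6 to racemic 1-(7-methoxy-2,2-dimethyl-2H-chromen-6-yl)ethan-1-ol F5. Lipase-catalysed kinetic resolution (immobilised Candida antarctica lipase B, vinyl acetate, MTBE, rt) should acylate the (R)-enantiomer to (1R)-1-(7-methoxy-2,2-dimethyl-2H-chromen-6-yl)ethyl acetate F6 and leave the (S)-alcohol 7, which is separated on Et3N-deactivated silica.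

**Further compounds**
F1 | step 1 | 1-(4-hydroxy-5-iodo-2-methoxyphenyl)ethan-1-one | COc1cc(O)c(I)cc1C(C)=O
F2 | step 1 | 1-(5-ethenyl-4-hydroxy-2-methoxyphenyl)ethan-1-one | COc1cc(O)c(C=C)cc1C(C)=O
F3 | step 1 | 1-{5-ethenyl-2-methoxy-4-[(2-methylbut-3-en-2-yl)oxy]phenyl}ethan-1-one | COc1cc(OC(C)(C)C=C)c(C=C)cc1C(C)=O
F4 | step 7 | tert-butyldimethyl({(2Z)-2-[4-methyl-2-({[tri(propan-2-yl)silyl]oxy}methoxy)phenyl]-3-(4,4,5,5-tetramethyl-1,3,2-dioxaborolan-2-yl)prop-2-en-1-yl}oxy)silane | CC(C)(C)[Si](C)(C)OC/C(=C\B1OC(C)(C)C(C)(C)O1)c1ccc(C)cc1OCO[Si](C(C)C)(C(C)C)C(C)C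
F5 | step 3 | racemic 1-(7-methoxy-2,2-dimethyl-2H-chromen-6-yl)ethan-1-ol | COc1cc2c(cc1C(C)O)C=CC(C)(C)O2
F6 | step 3 | (1R)-1-(7-methoxy-2,2-dimethyl-2H-chromen-6-yl)ethyl acetate | COc1cc2c(cc1[C@@H](C)OC(C)=O)C=CC(C)(C)O2
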